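## Retrosynthetic overview

1. Target ⇒ cut the ArCH2–C(ring) bond: a chiral dearomatized acylphloroglucinol whose vinylic methyl group is the latent bridge carbon (unmasked as an exo-methylene trione) plus an 8-acyl-5,7-dihydroxychromene.
2. Chiral dienone ⇒ cut the C(quaternary)–CH2(prenyl) bond: mirror-symmetric, fully substituted 3,5-dimethylphlorisobutyrophenone is made electrophilic at its C–Me carbons as an O-bound λ3-iodane (enolonium equivalent) and captured by a nucleophilic allylsilane. A chiral iodane picks one of the two enantiotopic faces of either carbon and sets the only stereocentre.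
3. Both halves ⇒ phlorisobutyrophenone (phloroglucinol + isobutyryl chloride): double C-methylation for one half, prenal annulation for the other.
4. Rings: both carbocycles come from phloroglucinol. The only ring built is the 2H-pyran (oxa-6π closure), before the halves are joined; ring A is dearomatized in the key step.

Assumption: the target and all dearomatized compounds are written in the enol tautomer of the given SMILES, and the descriptor S refers to that drawing.
Assumption: the (R,R)-iodoarene is taken to give the S centre; if the sense of induction is opposite, its (S,S)-enantiomer is used in the same way.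

## Route

Step 1
Reactants: 1 phloroglucinol (benzene-1,3,5-triol); 2 isobutyryl chloride (2-methylpropanoyl chloride)
Product: 3 2-methyl-1-(2,4,6-trihydroxyphenyl)propan-1-one (phlorisobutyrophenone)
Conditions: AlCl3 (4 equiv), PhNO2/CH2Cl2, rt then 50 °C; ice/aq. HCl
Reagents that add atoms: isobutyryl chloride 2, CC(C)C(Cl)=O
Why: Friedel–Crafts acylation of the very nucleophilic phloroglucinol ring (any O-acyl material is funnelled to the ketone by Fries rearrangement under AlCl3), the first acyl group deactivating the ring towards a second acylation.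

Step 2
Reactants: 3 phlorisobutyrophenone; 4 iodomethane
Product: 5 1-(2,4,6-trihydroxy-3,5-dimethylphenyl)-2-methylpropan-1-one
Conditions: NaOMe (3.0 equiv), MeI (2.2 equiv), MeOH, 0 °C to rt; aq. HCl; chromatography (mono-methyl fraction recycled)
Reagents that add atoms: iodomethane 4, CI
Why: Base-mediated C-methylation of the phloroglucinolate (soft MeI in a protic medium favours C- over O-alkylation) at both free ring carbons; the mirror-symmetric 3,5-dimethyl compound is separated from mono- and gem-dimethylated material, leaving every ring carbon substituted and the two C–Me carbons homotopic.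

Step 3
Reactants: 6 1-chloro-3-methylbut-2-ene (prenyl chloride); 7 chlorotrimethylsilane
Product: 9 trimethyl(2-methylbut-3-en-2-yl)silane, via prenylmagnesium chloride 8 (not isolated)
Conditions: Mg turnings (1.5 equiv), Me3SiCl (1.2 equiv), THF, 0 °C to rt (Barbier mode); fractional distillation
Reagents that add atoms: chlorotrimethylsilane 7, C[Si](C)(C)Cl
Why: Barbier-type Grignard silylation in which the primary prenyl Grignard 8 reacts with the small electrophile Me3SiCl predominantly through its γ-carbon (SE2'), placing silicon on the tertiary carbon; the minor primary prenylsilane is removed by distillation.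

Step 4
Reactants: 5 1-(2,4,6-trihydroxy-3,5-dimethylphenyl)-2-methylpropan-1-one; 9 trimethyl(2-methylbut-3-en-2-yl)silane
Product: 11 (4S)-3,5-dihydroxy-2,4-dimethyl-4-(3-methylbut-2-en-1-yl)-6-(2-methylpropanoyl)cyclohexa-2,5-dien-1-one, via aryloxy-λ3-iodane 10 (not isolated)
Conditions: (R,R)-2-iodo-1,3-bis[1-(mesitylcarbamoyl)ethoxy]benzene (1.05 equiv), mCPBA (1.0 equiv), CF3CO2H (2.2 equiv), 4 Å MS, CH2Cl2, rt, 2 h; this solution added to 5 (1.1 equiv) + 9 (3 equiv), CH2Cl2/CF3CH2OH 4:1, −40 to −20 °C; solid NaHCO3, filtration, chromatography (iodoarene recovered)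
Reagents that add atoms: trimethyl(2-methylbut-3-en-2-yl)silane 9, C=CC(C)(C)[Si](C)(C)C
Why: Proposed new method: the 4-OH of 5 (para to the acyl group, on the mirror plane) exchanges a trifluoroacetate on the chiral trivalent-iodine reagent to give 10, in which the ring is an enolonium (phenoxenium) equivalent with two electrophilic ortho C–Me carbons; allylsilane 9 attacks one of them through its unsubstituted CH2 terminus (SE2' with loss of the silyl group to trifluoroacetate, hence the linear prenyl group) as the iodoarene departs reductively, the C2-symmetric lactamide arms folded around iodine selecting carbon and face and so setting the S quaternary centre in a desymmetrizing dearomatization, while the acyl-bearing carbon is electronically deactivated and no ring C–H is left for a rearomatizing substitution; the closest known reaction types are the λ3-iodane-mediated dearomatizing ortho-allylation of 2-alkylarenols with allylsilanes, the allylation of ketone enolonium species with allylsilanes, and enantioselective phenol dearomatizations controlled by lactamide-type chiral iodoarenes.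

Step 5
Reactants: 3 phlorisobutyrophenone; 12 3-methylbut-2-enal (prenal)
Product: 14 1-(5,7-dihydroxy-2,2-dimethyl-2H-chromen-8-yl)-2-methylpropan-1-one, via prenylidene quinone methide 13 (not isolated)
Conditions: 12 (1.1 equiv), ethylenediammonium diacetate (0.2 equiv), THF, reflux; chromatography
Reagents that add atoms: 3-methylbut-2-enal 12, CC(C)=CC=O
Why: Amine-salt-catalysed Knoevenagel-type condensation of 12 at a free ring carbon of 3 gives quinone methide 13, which closes by oxa-6π electrocyclization; closure through the oxygen next to the acyl group gives the 8-acyl chromene 14, which is separated from the 6-acyl regioisomer formed by closure through the para oxygen.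

Step 6
Reactants: 11 (4S)-dienone; 14 1-(5,7-dihydroxy-2,2-dimethyl-2H-chromen-8-yl)-2-methylpropan-1-one
Product: 16 (4S)-2-{[5,7-dihydroxy-2,2-dimethyl-8-(2-methylpropanoyl)-2H-chromen-6-yl]methyl}-3,5-dihydroxy-4-methyl-4-(3-methylbut-2-en-1-yl)-6-(2-methylpropanoyl)cyclohexa-2,5-dien-1-one (CNP0301804.1), via exo-methylene trione 15 (not isolated)
Conditions: 14 (1.5 equiv), Ag2O (1.2 equiv), TEMPO (0.3 equiv), CH2Cl2, rt, dark; Celite filtration, chromatography
Reagents that add atoms: none
Why: Dehydrogenation of the vinylic methyl group of the silver enolate of the acidic trione 11 (single-electron oxidation by Ag2O, hydrogen-atom abstraction by TEMPO, which Ag2O regenerates) gives the quinone-methide-type Michael acceptor 15, which is captured by the only free aromatic carbon (C6) of 14 in a Michael/Friedel–Crafts alkylation followed by re-enolization; the quaternary stereocentre is not involved and is carried through unchanged.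

## Compound list

1 | phloroglucinol | Oc1cc(O)cc(O)c1 | starting material
2 | isobutyryl chloride | CC(C)C(Cl)=O | starting material
3 | 2-methyl-1-(2,4,6-trihydroxyphenyl)propan-1-one | CC(C)C(=O)c1c(O)cc(O)cc1O | intermediate
4 | iodomethane | CI | starting material
5 | 1-(2,4,6-trihydroxy-3,5-dimethylphenyl)-2-methylpropan-1-one | CC(C)C(=O)c1c(O)c(C)c(O)c(C)c1O | intermediate
6 | 1-chloro-3-methylbut-2-ene | CC(C)=CCCl | starting material
7 | chlorotrimethylsilane | C[Si](C)(C)Cl | starting material
8 | (3-methylbut-2-en-1-yl)magnesium chloride | CC(C)=CC[Mg]Cl | intermediate (not isolated)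
9 | trimethyl(2-methylbut-3-en-2-yl)silane | C=CC(C)(C)[Si](C)(C)C | intermediate
10 | aryloxy(trifluoroacetoxy)-λ3-iodane: 4-O of 5 bonded to the iodine of the (R,R)-iodoarene | CC(C)C(=O)c1c(O)c(C)c(OI(OC(=O)C(F)(F)F)c2c(O[C@H](C)C(=O)Nc3c(C)cc(C)cc3C)cccc2O[C@H](C)C(=O)Nc2c(C)cc(C)cc2C)c(C)c1O | intermediate (not isolated)
11 | (4S)-3,5-dihydroxy-2,4-dimethyl-4-(3-methylbut-2-en-1-yl)-6-(2-methylpropanoyl)cyclohexa-2,5-dien-1-one | CC(C)=CC[C@@]1(C)C(O)=C(C)C(=O)C(C(=O)C(C)C)=C1O | intermediate
12 | 3-methylbut-2-enal | CC(C)=CC=O | starting material
13 | 3,5-dihydroxy-6-(3-methylbut-2-en-1-ylidene)-2-(2-methylpropanoyl)cyclohexa-2,4-dien-1-one | CC(C)=CC=C1C(=O)C(C(=O)C(C)C)=C(O)C=C1O | intermediate (not isolated)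
14 | 1-(5,7-dihydroxy-2,2-dimethyl-2H-chromen-8-yl)-2-methylpropan-1-one | CC(C)C(=O)c1c(O)cc(O)c2C=CC(C)(C)Oc12 | intermediate
15 | 5-hydroxy-6-methyl-2-methylidene-6-(3-methylbut-2-en-1-yl)-4-(2-methylpropanoyl)cyclohex-4-ene-1,3-dione, quaternary centre as in 11 | CC(C)=CC[C@@]1(C)C(=O)C(=C)C(=O)C(C(=O)C(C)C)=C1O | intermediate (not isolated)
16 | (4S)-2-{[5,7-dihydroxy-2,2-dimethyl-8-(2-methylpropanoyl)-2H-chromen-6-yl]methyl}-3,5-dihydroxy-4-methyl-4-(3-methylbut-2-en-1-yl)-6-(2-methylpropanoyl)cyclohexa-2,5-dien-1-one | CC(C)=CC[C@@]1(C)C(O)=C(Cc2c(O)c3c(c(C(=O)C(C)C)c2O)OC(C)(C)C=C3)C(=O)C(C(=O)C(C)C)=C1O | target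

## Step count and risks

Total steps: 6. Longest linear sequence: 4 steps (1 → 3 → 5 → 11 → 16).

**Step 4 (most likely to fail).** The enantio-induction is untested. Benzylic oxidation of 5 to a quinone methide, or over-oxidation of 11, may also compete. Fallback, setting out from 5 and coming back at 11: the same enolonium prenylation is run with achiral PhI(OCOCF3)2 and 9 (CH2Cl2/CF3CH2OH, −40 °C) to give the racemic dienone F1. F1 is a vinylogous acid and is resolved classically: it is crystallized with whichever enantiomer of 1-phenylethylamine gives the less soluble diastereomeric salt with 11, and this salt, F2, is recrystallized to constant rotation. Partition of F2 between dilute HCl and EtOAc returns 11. Stereocontrol then rests on resolution and not on the reagent.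

**Step 6.** Ag2O/TEMPO may also oxidize the phenol 14 or the product, and 15 may be intercepted by 11 itself. Fallback, setting out from 11 and coming back at 16: 11 is oxidized with Ag2O and TEMPO (2.2 equiv) in the absence of the chromene, which traps the quinone methide as the isolable alkoxyamine F3 (TEMPO–O–CH2 on the former methyl carbon). F3 is then heated with 14 (PhMe, 80–90 °C). Thermal loss of 2,2,6,6-tetramethylpiperidin-1-ol releases 15 slowly and without any oxidant present, and 14 captures it to give 16.

**Step 3.** If silylation gives mainly the primary prenylsilane, or the isomers cannot be separated, step 4 would deliver the reverse-prenyl isomer. Fallback, setting out from 5 and coming back at 11: commercial allyltrimethylsilane replaces 9 in the step-4 reaction and gives the allyl dienone F4 with the same sense of induction. Cross-metathesis of F4 with 2-methylbut-2-ene (second-generation Grubbs catalyst (H2IMes)(PCy3)Cl2Ru=CHPh, CH2Cl2, 40 °C) converts allyl into prenyl and returns 11.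

## Further compounds

F1 | step 4 | racemic 3,5-dihydroxy-2,4-dimethyl-4-(3-methylbut-2-en-1-yl)-6-(2-methylpropanoyl)cyclohexa-2,5-dien-1-one | CC(C)=CCC1(C)C(O)=C(C)C(=O)C(C(=O)C(C)C)=C1O
F2 | step 4 | 1-phenylethylammonium salt of the (4S)-dienone 11 (one amine enantiomer, its stereocentre left unspecified in the SMILES) | CC(C)=CC[C@@]1(C)C(O)=C(C)C(=O)C(C(=O)C(C)C)=C1[O-].CC([NH3+])c1ccccc1
F3 | step 6 | (4S)-3,5-dihydroxy-4-methyl-4-(3-methylbut-2-en-1-yl)-6-(2-methylpropanoyl)-2-{[(2,2,6,6-tetramethylpiperidin-1-yl)oxy]methyl}cyclohexa-2,5-dien-1-one | CC(C)=CC[C@@]1(C)C(O)=C(CON2C(C)(C)CCCC2(C)C)C(=O)C(C(=O)C(C)C)=C1O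
F4 | step 3 | (4S)-3,5-dihydroxy-2,4-dimethyl-6-(2-methylpropanoyl)-4-(prop-2-en-1-yl)cyclohexa-2,5-dien-1-one | C=CC[C@@]1(C)C(O)=C(C)C(=O)C(C(=O)C(C)C)=C1O
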